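The constants of this flask are hidden, so its peak has to be reckoned from the readings of the earlier runs.

| flask | substrate | catalyst | remark | time |
|---|---|---|---|---|
| eta | 6.5 mM | 0.27 mol% | run made earlier |  |
| zeta | 26 mM | 0.27 mol% | run made earlier |  |
| theta | 13 mM | 0.54 mol% | run made earlier |  |
| flask | 13 mM | 0.27 mol% |  | 10 min |

- eta (time / min: target / %, substrate / %): 0.167: 10.2, 47.4; 0.200: 12.3, 41.8; 0.417: 13.9, 24.1; 0.833: 10.0, 16.3; 2.00: 5.9, 10.0; 4.00: 3.7, 4.4; 8.00: 0, 0
- zeta (time / min: target / %, substrate / %): 0.167: 21.1, 13.3; 0.200: 22.3, 11.7; 0.417: 27.2, 7.1; 0.833: 21.6, 6.6; 2.00: 7.0, 3.5; 4.00: 2.1, 0.5; 8.00: 0.9, 0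
- theta (time / min: target / %, substrate / %): 0.167: 22.2, 15.1; 0.250: 22.9, 9.9; 0.833: 16.2, 5.0; 2.50: 1.6, 2.9; 8.00: 0, 0

(readings scatter by 1 percentage point)

* the best time, 10 min at the latest, for target
* the amount of target, in percent of the substrate charged, at that time
* earliest time at which at least nineteen twentieths of that best amount are there, in min
* latest time at which they still are, in min

- a reading or a percentage of target counts all its forms, free or not
- a reading of substrate is of its free form alone

Eta and zeta share the flask's loading, and both read highest at 0.417 min, with 13.9% and 27.2% of target. The flask's substrate charge is twice eta's and half zeta's. A first estimate therefore assumes that each doubling of the charge multiplies the peak by one factor, the charge gain, here 1.40. The estimate for the flask's peak is then 19.4%.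

Two doubts follow. Each peak is a single reading with a scatter of 1 percentage point, so the estimate carries scatter too. Worse, the charge gain mixes two changes, since catalyst goes from 0.0176 mM in eta to 0.0351 mM in the flask. Theta separates them: it has the flask's substrate charge and twice its loading, and it reads 22.9% at 0.250 min. Theta's highest reading over the estimate is 1.18, the loading gain: the factor on the peak of target per doubling of the loading at a fixed substrate charge. It is smaller than the charge gain. Eta has one reading between 0.200 min and 0.833 min, so no window is reckoned here.

The forecast puts the peak at 0.39 min with 20.5%, and the asked level from 0.27 min to 0.55 min, on the ground that “Higher concentration raises the yield but barely moves the peak time”. Its peak stands 1.1 points above the estimate here.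

The flask gives 18.7% at 0.360 min, and the asked level holds from 0.224 min, earlier than the forecast's opening, to 0.590 min.

    substrate + catalyst ⇌ target + catalyst, rate k1*[substrate]*[catalyst] forward; the back reaction follows from the equilibrium constant (K = 5.00, k = 990 /M/s)
    target ⇌ isomer of the product A (K = 0.510, k = 0.0150 /s)
    isomer of the product A + catalyst ⇌ isomer of the product B + catalyst, rate k3*[catalyst]*[isomer of the product A] forward; the back reaction follows from the equilibrium constant (K = 1.00, k = 210 /M/s)
    isomer of the product B + catalyst ⇌ substrate + catalyst, rate k4*[catalyst]*[isomer of the product B] forward; the back reaction follows from the equilibrium constant (k = 1200 /M/s)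
    substrate + target ⇌ idle adduct, settled at all times (K = 2400 /M)
    target → over-reaction product (k = 0.170 /s)

At 0.360 min the flask's idle adduct stands at 30.7%, a figure in which it counts as two, and each adduct counts as one target in the peak. Carried from the flask to 0.68 mol% of catalyst, the loading gain gives 23.2%, and that neighbour flask gives 23.3%.

(All runs stem from a simulated flask on assumed constants, noise included.)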